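**Plan**

Retrosynthesis: the C4–C5 epoxide oxygen is removed first. The ten-membered ring is then cut between C1 and C10 at the C1 carbinol level, which leaves an acyclic ynal. The chain is cut at C5–C6 (alkenylzinc plus aldehyde) and at C8–C9 (propargylboration), and the butenolide is traced back to a 3,4-disubstituted furan.
Enabling feature: the 2-methylene-1-one unit C14=C10–C1=O is the exo adduct of an aldehyde with a terminal alkyne. The butenolide ring (O–C12–C11=C7–C6) and the E C4=C5 alkene stiffen and fold the chain so that C1 and C10 can meet.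
Forward order: furan ring (bought) → C8 stereocentre and tiglate → furan oxidized to the hydroxybutenolide and opened → C5–C6 union with closure of the butenolide ring → ten-membered carbocycle (C1–C10) → C13 acetate and C1 ketone → epoxide ring last.
Stereochemistry: C8 from chiral phosphoric acid-catalysed propargylboration; C6 from amino alcohol-controlled alkenylzinc addition; the C4=C5 geometry from carboalumination; the C4/C5 epoxide from peripheral attack on the macrocycle, directed by C6; the C1 carbinol is transient.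

Key step: step 11

Remark: atoms carry germacrane numbers (C1 ketone carbon; C10 bears the exocyclic methylene C14; C4/C5 epoxide carbons with methyl C15 on C4; C6 lactone CH; C7=C11 butenolide alkene; C12 lactone carbonyl; C13 acetoxymethyl carbon; C8 ester-bearing carbon); TBS = tert-butyldimethylsilyl, TES = triethylsilyl, tigloyl/tiglate = (2E)-2-methylbut-2-enoyl ester; compounds 1, 4, 7 and 12 are taken as commercial.

Step 1
Reactants: 1 furan-3,4-diyldimethanol
Product: 2 [4-(TBSO-methyl)furan-3-yl]methanol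
Conditions: NaH (1.0 equiv), THF, 0 °C; TBSCl (1.0 equiv), 0 °C to rt
Reagents that add atoms: tert-butyl(chloro)dimethylsilane CC(C)(C)[Si](C)(C)Cl
Why: Monodeprotonation of the symmetric diol gives a poorly soluble monoalkoxide that is silylated once (desymmetrization by O-monosilylation), which differentiates the future C13 and C8 carbons.

Step 2
Reactants: 2 [4-(TBSO-methyl)furan-3-yl]methanol
Product: 3 4-(TBSO-methyl)furan-3-carbaldehyde
Conditions: MnO2 (activated, excess), CH2Cl2, rt
Reagents that add atoms: none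
Why: MnO2 oxidizes the furfuryl-type (heteroaryl) carbinol to the aldehyde and leaves the silyl ether alone (oxidation of an activated alcohol).

Step 3
Reactants: 3 4-(TBSO-methyl)furan-3-carbaldehyde; 4 allenylboronic acid pinacol ester
Product: 6 (1S)-1-[4-(TBSO-methyl)furan-3-yl]but-3-yn-1-ol, via borate ester 5 (not isolated)
Conditions: (S)-TRIP (10 mol %), 4 Å molecular sieves, toluene, −20 °C; then H2O
Reagents that add atoms: none
Why: Chiral phosphoric acid-catalysed propargylboration through a closed six-membered transition state (allenyl-to-propargyl transposition) should give the homopropargylic borate; the (S) acid is expected to direct attack to the Si face of the aldehyde and so set C8 as S, by analogy with the R alcohols that the (R) acid gives with aryl aldehydes.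

Step 4
Reactants: 6 (1S)-1-[4-(TBSO-methyl)furan-3-yl]but-3-yn-1-ol; 7 tigloyl chloride
Product: 8 (1S)-1-[4-(TBSO-methyl)furan-3-yl]but-3-yn-1-yl tiglate
Conditions: pyridine, DMAP (cat.), CH2Cl2, 0 °C
Reagents that add atoms: none
Why: DMAP-catalysed acylation of the secondary alcohol installs the C8 ester early, with the thermodynamically preferred E geometry of the tiglate retained (nucleophilic-catalysed esterification).

Step 5
Reactants: 8 (1S)-1-[4-(TBSO-methyl)furan-3-yl]but-3-yn-1-yl tiglate
Product: 10 (1S)-1-[4-(TBSO-methyl)-2-hydroxy-5-oxo-2,5-dihydrofuran-3-yl]but-3-yn-1-yl tiglate (both lactol epimers), via furan endoperoxide 9 (not isolated)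
Conditions: O2, visible light, tetraphenylporphyrin (cat.), iPr2NEt, CH2Cl2, −78 °C
Reagents that add atoms: dioxygen O=O
Why: [4+2] addition of singlet oxygen to the furan gives the endoperoxide, and the hindered amine should remove the less shielded bridgehead hydrogen, the one next to the CH2OTBS-bearing carbon (Kornblum–DeLaMare-type fragmentation), so that this carbon becomes the lactone carbonyl C12 and the carbon next to the branched C8 substituent becomes the lactol C6.

Step 6
Reactants: 10 (1S)-1-[4-(TBSO-methyl)-2-hydroxy-5-oxo-2,5-dihydrofuran-3-yl]but-3-yn-1-yl tiglate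
Product: 11 methyl (2Z,4S)-3-formyl-2-(TBSO-methyl)-4-(tigloyloxy)hept-2-en-6-ynoate
Conditions: Me3SiCHN2, MeOH/toluene, 0 °C
Reagents that add atoms: trimethylsilyldiazomethane C[Si](C)(C)C=[N+]=[N-]
Why: The ring-opened (Z)-formylacrylic acid tautomer of the pseudo-acid is O-methylated by the diazoalkane, which frees the C6 aldehyde as a normal ester (diazoalkane esterification).

Step 7
Reactants: 12 pent-4-yn-1-ol
Product: 14 (4E)-5-iodo-4-methylpent-4-en-1-ol, via alkenylalane 13 (not isolated)
Conditions: AlMe3 (3 equiv), Cp2ZrCl2 (0.25 equiv), CH2Cl2, 0 °C to rt; then I2, THF, −30 to 0 °C; aq NaHCO3/Na2S2O3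
Reagents that add atoms: trimethylaluminium C[Al](C)C; diiodine [I][I]
Why: Negishi carboalumination adds methyl and aluminium syn across the alkyne with methyl on the internal carbon, and iodinolysis with retention gives the E iodide that carries the C4=C5 geometry and the C15 methyl.

Step 8
Reactants: 14 (4E)-5-iodo-4-methylpent-4-en-1-ol
Product: 15 triethyl{[(4E)-5-iodo-4-methylpent-4-en-1-yl]oxy}silane
Conditions: Et3SiCl, imidazole, CH2Cl2, 0 °C
Reagents that add atoms: chlorotriethylsilane CC[Si](Cl)(CC)CC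
Why: Silylation masks the future C1 oxygen as a TES ether that stands the lithiation and can later be oxidized selectively beside the TBS ether (O-silylation).

Step 9
Reactants: 15 triethyl{[(4E)-5-iodo-4-methylpent-4-en-1-yl]oxy}silane; 11 methyl (2Z,4S)-3-formyl-2-(TBSO-methyl)-4-(tigloyloxy)hept-2-en-6-ynoate
Product: 19 (1S)-1-[(2R)-2-[(1E)-2-methyl-5-(TESO)pent-1-en-1-yl]-5-oxo-4-(TBSO-methyl)-2,5-dihydrofuran-3-yl]but-3-yn-1-yl tiglate, via alkenyllithium 16 (not isolated), via dialkenylzinc 17 (not isolated), via hydroxy ester 18 (not isolated)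
Conditions: 15 (2.2 equiv), t-BuLi (4.4 equiv), Et2O, −78 °C; ZnCl2 (1.1 equiv), −78 to 0 °C; N,N,N′,N′-tetraethylethylenediamine, (+)-MIB (10 mol %), toluene/hexanes; then 11, 0 °C; aq NH4Cl
Reagents that add atoms: none
Why: Iodine–lithium exchange and transmetalation give a dialkenylzinc that adds to the aldehyde under amino alcohol catalysis (catalytic asymmetric alkenylzinc addition); (+)-MIB is expected to direct the alkenyl group to the Re face of C6, its enantiomer being known for Si-face delivery, and the zinc alkoxide then closes the butenolide onto the cis methyl ester.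

Step 10
Reactants: 19 (1S)-1-[(2R)-2-[(1E)-2-methyl-5-(TESO)pent-1-en-1-yl]-5-oxo-4-(TBSO-methyl)-2,5-dihydrofuran-3-yl]but-3-yn-1-yl tiglate
Product: 20 (1S)-1-[(2R)-2-[(1E)-2-methyl-5-oxopent-1-en-1-yl]-5-oxo-4-(TBSO-methyl)-2,5-dihydrofuran-3-yl]but-3-yn-1-yl tiglate
Conditions: (COCl)2, DMSO, CH2Cl2, −78 to −30 °C; then Et3N, −78 to 0 °C
Reagents that add atoms: none
Why: Swern conditions cleave the primary TES ether and oxidize the resulting alkoxysulfonium salt in one operation while the bulkier primary TBS ether survives (direct Swern oxidation of a triethylsilyl ether), which unveils the C1 aldehyde.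

Step 11
Reactants: 20 (1S)-1-[(2R)-2-[(1E)-2-methyl-5-oxopent-1-en-1-yl]-5-oxo-4-(TBSO-methyl)-2,5-dihydrofuran-3-yl]but-3-yn-1-yl tiglate
Product: 21 (4E,6R,8S)-13-(TBSO)-1-(TESO)-8-(tigloyloxy)germacra-4,7(11),10(14)-trien-12,6-olide (both C1 epimers)
Conditions: Ni(cod)2 (20 mol %) premixed with DP-IPr [1,3-bis(2,6-diisopropylphenyl)-4,5-diphenylimidazol-2-ylidene] (20 mol %), Et3SiH (3 equiv), THF, rt; 20 added by syringe pump (final 0.002 M)
Reagents that add atoms: triethylsilane CC[SiH](CC)CC
Why: Zerovalent nickel bearing one bulky N-heterocyclic carbene binds the aldehyde and the terminal alkyne of 20 and couples them by oxidative cyclization to a five-membered oxanickelacycle in which C1 is bonded to C10; σ-bond metathesis with Et3SiH and C–H reductive elimination then deliver the C1 silyl ether and the C14 methylene. The closest known reaction type is the ligand-controlled nickel-catalysed reductive macrocyclization of terminal ynals (aldehyde–alkyne reductive coupling). The ten-membered carbocycle closes in the exo-dig mode: the new bond goes to the internal alkyne carbon, so C14 stays outside the ring. The new stereocentre at C1 is not controlled and need not be, since both epimers are oxidized to the same ketone in step 14. The step needs exo over endo regioselectivity, ring closure over oligomerization, and no ionization of the allylic C8 ester: the first is secured by the terminal alkyne, whose small C14–H end sits next to the bulky carbene in the metallacycle; the second by the rigid butenolide ring and the E C4=C5 alkene, which fold the C1–C5 chain over the C8–C10 arm, together with slow addition; the third by the tetrasubstituted, hindered butenolide alkene and by keeping O13 as a silyl ether.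

Step 12
Reactants: 21 (4E,6R,8S)-13-(TBSO)-1-(TESO)-8-(tigloyloxy)germacra-4,7(11),10(14)-trien-12,6-olide
Product: 22 (4E,6R,8S)-1,13-dihydroxy-8-(tigloyloxy)germacra-4,7(11),10(14)-trien-12,6-olide (both C1 epimers)
Conditions: HF·pyridine, pyridine, THF, 0 °C to rt
Reagents that add atoms: none
Why: Buffered fluoride cleaves the secondary TES and the primary TBS ether without base, so the esters and the base-sensitive butenolide should stay intact (desilylation).

Step 13
Reactants: 22 (4E,6R,8S)-1,13-dihydroxy-8-(tigloyloxy)germacra-4,7(11),10(14)-trien-12,6-olide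
Product: 23 (4E,6R,8S)-13-acetoxy-1-hydroxy-8-(tigloyloxy)germacra-4,7(11),10(14)-trien-12,6-olide (both C1 epimers)
Conditions: Ac2O (1.1 equiv), 2,4,6-collidine, CH2Cl2, −20 °C
Reagents that add atoms: acetic anhydride CC(=O)OC(C)=O
Why: The unhindered primary C13 alcohol should be acetylated much faster than the secondary C1 alcohol flanked by the ring (chemoselective acylation with a weak base).

Step 14
Reactants: 23 (4E,6R,8S)-13-acetoxy-1-hydroxy-8-(tigloyloxy)germacra-4,7(11),10(14)-trien-12,6-olide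
Product: 24 (4E,6R,8S)-13-acetoxy-1-oxo-8-(tigloyloxy)germacra-4,7(11),10(14)-trien-12,6-olide
Conditions: Dess–Martin periodinane, NaHCO3, CH2Cl2, 0 °C
Reagents that add atoms: none
Why: Dess–Martin oxidation of the secondary allylic alcohol gives the cross-conjugated 2-methylene ketone under buffered, non-nucleophilic conditions and removes the uncontrolled C1 stereocentre.

Step 15
Reactants: 24 (4E,6R,8S)-13-acetoxy-1-oxo-8-(tigloyloxy)germacra-4,7(11),10(14)-trien-12,6-olide
Product: 25 (4R,5R,6S,8S)-13-acetoxy-4,5-epoxy-1-oxo-8-(tigloyloxy)germacra-7(11),10(14)-dien-12,6-olide (CNP0225286.1)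
Conditions: mCPBA (1.1 equiv), NaHCO3, CH2Cl2, 0 °C
Reagents that add atoms: 3-chloroperoxybenzoic acid OOC(=O)c1cccc(Cl)c1
Why: The peracid should attack the only electron-rich alkene, C4=C5, from the outer face of the (E)-cyclodecene, which is the face carrying the C6–O bond when C6–H eclipses the C15 methyl (minimized allylic 1,3-strain); this sets 4R,5R relative to C6 as in the epoxidation of related (E)-germacr-4-en-12,6-olides (Prilezhaev epoxidation under macrocyclic control).

**Compound list**

1 | furan-3,4-diyldimethanol | OCc1cocc1CO | starting material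
2 | [4-(TBSO-methyl)furan-3-yl]methanol | OCc1cocc1CO[Si](C)(C)C(C)(C)C | intermediate
3 | 4-(TBSO-methyl)furan-3-carbaldehyde | O=Cc1cocc1CO[Si](C)(C)C(C)(C)C | intermediate
4 | allenylboronic acid pinacol ester (4,4,5,5-tetramethyl-2-(propa-1,2-dien-1-yl)-1,3,2-dioxaborolane) | C=C=CB1OC(C)(C)C(C)(C)O1 | starting material
5 | pinacol borate of alcohol 6 (O–B bond at C8, S at C8) | C#CC[C@H](OB1OC(C)(C)C(C)(C)O1)c1cocc1CO[Si](C)(C)C(C)(C)C | intermediate
6 | (1S)-1-[4-(TBSO-methyl)furan-3-yl]but-3-yn-1-ol | C#CC[C@H](O)c1cocc1CO[Si](C)(C)C(C)(C)C | intermediate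
7 | tigloyl chloride, (2E)-2-methylbut-2-enoyl chloride | C/C=C(\C)C(Cl)=O | starting material
8 | (1S)-1-[4-(TBSO-methyl)furan-3-yl]but-3-yn-1-yl tiglate | C#CC[C@H](OC(=O)/C(C)=C/C)c1cocc1CO[Si](C)(C)C(C)(C)C | intermediate
9 | furan endoperoxide of 8: 2,3,7-trioxabicyclo[2.2.1]hept-5-ene with the (1S)-1-(tigloyloxy)but-3-ynyl group on C5 and CH2OTBS on C6 (both faces) | C#CC[C@H](OC(=O)/C(C)=C/C)C1=C(CO[Si](C)(C)C(C)(C)C)C2OOC1O2 | intermediate
10 | (1S)-1-[4-(TBSO-methyl)-2-hydroxy-5-oxo-2,5-dihydrofuran-3-yl]but-3-yn-1-yl tiglate (both lactol epimers) | C#CC[C@H](OC(=O)/C(C)=C/C)C1=C(CO[Si](C)(C)C(C)(C)C)C(=O)OC1O | intermediate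
11 | methyl (2Z,4S)-3-formyl-2-(TBSO-methyl)-4-(tigloyloxy)hept-2-en-6-ynoate | C#CC[C@H](OC(=O)/C(C)=C/C)/C(C=O)=C(\CO[Si](C)(C)C(C)(C)C)C(=O)OC | intermediate
12 | pent-4-yn-1-ol | C#CCCCO | starting material
13 | (E)-alkenylalane: dimethyl{(1E)-5-[(dimethylalumanyl)oxy]-2-methylpent-1-en-1-yl}alumane | C[Al](C)/C=C(\C)CCCO[Al](C)C | intermediate
14 | (4E)-5-iodo-4-methylpent-4-en-1-ol | OCCC/C(C)=C/I | intermediate
15 | triethyl{[(4E)-5-iodo-4-methylpent-4-en-1-yl]oxy}silane | CC[Si](CC)(CC)OCCC/C(C)=C/I | intermediate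
16 | [(1E)-2-methyl-5-(TESO)pent-1-en-1-yl]lithium | [Li]/C=C(\C)CCCO[Si](CC)(CC)CC | intermediate
17 | bis[(1E)-2-methyl-5-(TESO)pent-1-en-1-yl]zinc | CC[Si](CC)(CC)OCCC/C(C)=C/[Zn]/C=C(\C)CCCO[Si](CC)(CC)CC | intermediate
18 | methyl (2E,4S)-3-[(1R,2E)-1-hydroxy-3-methyl-6-(TESO)hex-2-en-1-yl]-2-(TBSO-methyl)-4-(tigloyloxy)hept-2-en-6-ynoate (present as its zinc alkoxide; same alkene geometry as 11) | C#CC[C@H](OC(=O)/C(C)=C/C)/C([C@H](O)/C=C(\C)CCCO[Si](CC)(CC)CC)=C(\CO[Si](C)(C)C(C)(C)C)C(=O)OC | intermediate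
19 | (1S)-1-[(2R)-2-[(1E)-2-methyl-5-(TESO)pent-1-en-1-yl]-5-oxo-4-(TBSO-methyl)-2,5-dihydrofuran-3-yl]but-3-yn-1-yl tiglate | C#CC[C@H](OC(=O)/C(C)=C/C)C1=C(CO[Si](C)(C)C(C)(C)C)C(=O)O[C@@H]1/C=C(\C)CCCO[Si](CC)(CC)CC | intermediate
20 | (1S)-1-[(2R)-2-[(1E)-2-methyl-5-oxopent-1-en-1-yl]-5-oxo-4-(TBSO-methyl)-2,5-dihydrofuran-3-yl]but-3-yn-1-yl tiglate | C#CC[C@H](OC(=O)/C(C)=C/C)C1=C(CO[Si](C)(C)C(C)(C)C)C(=O)O[C@@H]1/C=C(\C)CCC=O | intermediate
21 | (4E,6R,8S)-13-(TBSO)-1-(TESO)-8-(tigloyloxy)germacra-4,7(11),10(14)-trien-12,6-olide (both C1 epimers) | C=C1C[C@H](OC(=O)/C(C)=C/C)C2=C(CO[Si](C)(C)C(C)(C)C)C(=O)O[C@@H]2/C=C(\C)CCC1O[Si](CC)(CC)CC | intermediate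
22 | (4E,6R,8S)-1,13-dihydroxy-8-(tigloyloxy)germacra-4,7(11),10(14)-trien-12,6-olide (both C1 epimers) | C=C1C[C@H](OC(=O)/C(C)=C/C)C2=C(CO)C(=O)O[C@@H]2/C=C(\C)CCC1O | intermediate
23 | (4E,6R,8S)-13-acetoxy-1-hydroxy-8-(tigloyloxy)germacra-4,7(11),10(14)-trien-12,6-olide (both C1 epimers) | C=C1C[C@H](OC(=O)/C(C)=C/C)C2=C(COC(C)=O)C(=O)O[C@@H]2/C=C(\C)CCC1O | intermediate
24 | (4E,6R,8S)-13-acetoxy-1-oxo-8-(tigloyloxy)germacra-4,7(11),10(14)-trien-12,6-olide | C=C1C[C@H](OC(=O)/C(C)=C/C)C2=C(COC(C)=O)C(=O)O[C@@H]2/C=C(\C)CCC1=O | intermediate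
25 | (4R,5R,6S,8S)-13-acetoxy-4,5-epoxy-1-oxo-8-(tigloyloxy)germacra-7(11),10(14)-dien-12,6-olide (CNP0225286.1) | C=C1C[C@H](OC(=O)/C(C)=C/C)C2=C(COC(C)=O)C(=O)O[C@@H]2[C@H]2O[C@]2(C)CCC1=O | target

**Step count and risks**

Total steps: 15. Longest linear sequence: 13 (steps 1–6 and 9–15); steps 7 and 8 build the C1–C5 iodide that joins in step 9.

Steps most likely to fail, riskiest first:

Step 11. The closure may go to the terminal alkyne carbon and give the eleven-membered endo ring, the ynal may oligomerize, the aldehyde may simply be hydrosilylated, or nickel may ionize the allylic C8 ester. The fallback closes the same bond by an alkenylchromium addition. It sets out from 19: molybdenum-catalysed Markovnikov hydrostannation (Bu3SnH, Mo(CO)3(CNtBu)3 cat., hydroquinone, THF, 55 °C) should give the 2-stannyl-1-alkene F1, and iodine (CH2Cl2, 0 °C) the 2-iodo-1-alkene F2. The Swern conditions of step 10 convert the TES ether into the iodo aldehyde F3. An intramolecular Nozaki–Hiyama–Kishi reaction (CrCl2, NiCl2 cat., DMSO/THF, rt, high dilution) should then give the macrocyclic allylic alcohol F4 as C1 epimers. HF·pyridine removes the TBS group and the route is rejoined at 22.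

Step 9. Facial control at C6 may be eroded by mismatch between the ligand and the C8 stereocentre, by salt-promoted background addition, or by chelation of zinc to the ester groups. The fallback gives up reagent control and recycles the wrong epimer. It sets out from 15 and 11: a Nozaki–Hiyama–Kishi coupling without chiral ligand (CrCl2, NiCl2 cat., DMSO, rt) should give 19 together with its C6 epimer F5, which are diastereomers and separable. F5 is converted with TBSOTf and Et3N into the 2-silyloxyfuran F6, in which C6 is planar. Mild hydrolysis (AcOH, H2O, THF, 0 °C) reprotonates C6 and returns a mixture of 19 and F5 for another separation, so the route is rejoined at 19.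

Step 5. The base-induced fragmentation of the endoperoxide may show low regioselectivity and also give the isomer with the carbonyl next to the C8-bearing carbon. The fallback marks C12 with silicon before the oxidation. It sets out from 3: in situ protection of the aldehyde as its α-amino alkoxide (lithium 4-methylpiperazin-1-ide, THF, −78 °C), lithiation of the free α-position next to the CH2OTBS-bearing carbon (n-BuLi) and quenching with Me3SiCl should give the silyl aldehyde F7 after aqueous work-up. The conditions of step 3 give, through the borate F8, the alcohol F9, and the conditions of step 4 give the tiglate F10. Photooxygenation of F10 without amine (O2, visible light, tetraphenylporphyrin, CH2Cl2, −78 °C) is regiospecific, because the silyl group migrates to the peroxide oxygen and its carbon becomes the lactone carbonyl; hydrolysis of the silyl ester on work-up gives 10, where the route is rejoined.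

Further compounds
F1 | step 11 | (1S)-1-[(2R)-2-[(1E)-2-methyl-5-(TESO)pent-1-en-1-yl]-5-oxo-4-(TBSO-methyl)-2,5-dihydrofuran-3-yl]-3-(tributylstannyl)but-3-en-1-yl tiglate | C=C([Sn](CCCC)(CCCC)CCCC)C[C@H](OC(=O)/C(C)=C/C)C1=C(CO[Si](C)(C)C(C)(C)C)C(=O)O[C@@H]1/C=C(\C)CCCO[Si](CC)(CC)CC
F2 | step 11 | (1S)-3-iodo-1-[(2R)-2-[(1E)-2-methyl-5-(TESO)pent-1-en-1-yl]-5-oxo-4-(TBSO-methyl)-2,5-dihydrofuran-3-yl]but-3-en-1-yl tiglate | C=C(I)C[C@H](OC(=O)/C(C)=C/C)C1=C(CO[Si](C)(C)C(C)(C)C)C(=O)O[C@@H]1/C=C(\C)CCCO[Si](CC)(CC)CC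
F3 | step 11 | (1S)-3-iodo-1-[(2R)-2-[(1E)-2-methyl-5-oxopent-1-en-1-yl]-5-oxo-4-(TBSO-methyl)-2,5-dihydrofuran-3-yl]but-3-en-1-yl tiglate | C=C(I)C[C@H](OC(=O)/C(C)=C/C)C1=C(CO[Si](C)(C)C(C)(C)C)C(=O)O[C@@H]1/C=C(\C)CCC=O
F4 | step 11 | (4E,6R,8S)-1-hydroxy-13-(TBSO)-8-(tigloyloxy)germacra-4,7(11),10(14)-trien-12,6-olide (both C1 epimers) | C=C1C[C@H](OC(=O)/C(C)=C/C)C2=C(CO[Si](C)(C)C(C)(C)C)C(=O)O[C@@H]2/C=C(\C)CCC1O
F5 | step 9 | C6 epimer of 19: (1S)-1-[(2S)-2-[(1E)-2-methyl-5-(TESO)pent-1-en-1-yl]-5-oxo-4-(TBSO-methyl)-2,5-dihydrofuran-3-yl]but-3-yn-1-yl tiglate | C#CC[C@H](OC(=O)/C(C)=C/C)C1=C(CO[Si](C)(C)C(C)(C)C)C(=O)O[C@H]1/C=C(\C)CCCO[Si](CC)(CC)CC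
F6 | step 9 | (1S)-1-[5-(TBSO)-4-(TBSO-methyl)-2-[(1E)-2-methyl-5-(TESO)pent-1-en-1-yl]furan-3-yl]but-3-yn-1-yl tiglate | C#CC[C@H](OC(=O)/C(C)=C/C)c1c(CO[Si](C)(C)C(C)(C)C)c(O[Si](C)(C)C(C)(C)C)oc1/C=C(\C)CCCO[Si](CC)(CC)CC
F7 | step 5 | 4-(TBSO-methyl)-5-(trimethylsilyl)furan-3-carbaldehyde | O=Cc1coc([Si](C)(C)C)c1CO[Si](C)(C)C(C)(C)C
F8 | step 5 | pinacol borate of alcohol F9 (O–B bond at C8, S at C8) | C#CC[C@H](OB1OC(C)(C)C(C)(C)O1)c1coc([Si](C)(C)C)c1CO[Si](C)(C)C(C)(C)C
F9 | step 5 | (1S)-1-[4-(TBSO-methyl)-5-(trimethylsilyl)furan-3-yl]but-3-yn-1-ol | C#CC[C@H](O)c1coc([Si](C)(C)C)c1CO[Si](C)(C)C(C)(C)C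
F10 | step 5 | (1S)-1-[4-(TBSO-methyl)-5-(trimethylsilyl)furan-3-yl]but-3-yn-1-yl tiglate | C#CC[C@H](OC(=O)/C(C)=C/C)c1coc([Si](C)(C)C)c1CO[Si](C)(C)C(C)(C)C
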